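**Direct plan and its weak points** (rings lettered A to G along the chain, A = 2,4,6-trihydroxyphenoxy end, G = 3,4,5-trihydroxyphenoxy end)

A direct plan would grow the chain from seven O-methylated arenes, one ether bond at a time, each by turning an aryl iodide into an aryl(trimethoxyphenyl)iodonium salt and passing the aryl group to a 2,6-dimethoxyphenoxide. Ring C would enter as iodide mesylate A1, ring E as iodide mesylate A2, and the last union would join tetramer iodide A3 to trimer phenol A4.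
- The iodonium unions, worst the last one (A3 with A4): a trivalent iodine species would meet 4-oxygenated 2,6-dimethoxyphenoxides, the classic substrates for oxidation by such iodanes, and the aryl group that leaves iodine would be chosen between two electron-rich ligands.
- The run-up to A2 and A1 (formylation, Dakin oxidation, mesylation, later mesylate hydrolysis): four to five operations per ring that form no bond of the skeleton, the first with doubtful regiochemistry.
- The two arylations at ring C: both neighbouring ether bonds would be made at the most hindered carbon and oxygen of the route, after an iodination that must choose between two free ring positions.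

**Retrosynthetic overview of the new route**

The cut goes through ring C itself (C1–O–ring B, C2–H, C3–OH, C4–OH, C5–OH, C6–O–ring D). This pentaoxygenated ring would not be carried in but built in the fragment union, from the two carbons of aryl ethynyl ether 10 (C2–H, C1–O–B) and the four carbons of squaric acid in cyclobutenone 26 (C6–O–D, C5, C4, C3).
Both ether oxygens at ring C would first be bonded to non-aromatic carbon (a dichlorovinyl ether, a squarate ester) by simple substitutions, so no arylation at ring C would be needed.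
Rings A, B, D, E, F and G would come from commercial arenes; ring C is the only ring formed, and it is formed last. Their four ether bonds would be made by SNAr on fluorobenzaldehydes, whose formyl group is then turned into the next phenol by Dakin oxidation, plus one Chan–Lam arylation.
There would be no trivalent iodine, no sulfonate protection and no ring C building block; the risk sits in one step.

Key step: step 14

**Route**

Step 1
Reactants: 1 2,4,6-trimethoxyphenol; 2 4-fluoro-2,6-dimethoxybenzaldehyde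
Product: 3 2,6-dimethoxy-4-(2,4,6-trimethoxyphenoxy)benzaldehyde (A–B aldehyde)
Conditions: K2CO3 (2 equiv), DMSO, 110 °C, Ar
Reagents that add atoms: none
Why: Nucleophilic aromatic substitution (addition–elimination): the fluorine of 2 is para to the formyl group and flanked by two C–H, so even the di-ortho-substituted phenoxide of 1 should attack there, and both methoxy groups of 2 are meta to the reacting carbon.

Step 2
Reactants: 3 A–B aldehyde
Product: 5 2,6-dimethoxy-4-(2,4,6-trimethoxyphenoxy)phenol (A–B phenol), via aryl formate 4 (not isolated)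
Conditions: mCPBA (1.3 equiv), NaHCO3, CH2Cl2, 0 °C to rt; then K2CO3 (0.2 equiv), MeOH, rt
Reagents that add atoms: 3-chloroperbenzoic acid, OOC(=O)c1cccc(Cl)c1
Why: Dakin-type Baeyer–Villiger oxidation: the electron-rich aryl group migrates to give formate 4, and methanolysis frees the phenol, so the formyl group that activated step 1 becomes the oxygen needed next.

Step 3
Reactants: 5 A–B phenol; 6 trichloroethylene
Product: 7 2-[(E)-1,2-dichloroethenyloxy]-1,3-dimethoxy-5-(2,4,6-trimethoxyphenoxy)benzene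
Conditions: K2CO3 (2 equiv), DMF, 70 °C
Reagents that add atoms: none
Why: Base turns trichloroethylene into dichloroacetylene in situ and the phenoxide adds to it (anti addition, hence the E ether); this elimination–addition with a small linear electrophile is not hindered by the two ortho methoxy groups and puts the ring B oxygen on the carbon that becomes C1 of ring C.

Step 4
Reactants: 7 dichlorovinyl ether
Product: 10 2-(ethynyloxy)-1,3-dimethoxy-5-(2,4,6-trimethoxyphenoxy)benzene (A–B ethynyl ether), via chloroethynyl ether 8 (not isolated), via lithium acetylide 9 (not isolated)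
Conditions: n-BuLi (2.5 equiv), Et2O, −78 to −40 °C; then MeOH, −78 °C
Reagents that add atoms: none
Why: Elimination of HCl gives chloroalkyne 8, chlorine–lithium exchange gives acetylide 9 and protonation gives the aryl ethynyl ether (the standard ynol ether synthesis from dichlorovinyl ethers); aryl methyl ethers should not be metalated at −78 °C.

Step 5
Reactants: 11 4-bromo-2,6-dimethoxyphenol; 12 2-fluoro-4,6-dimethoxybenzaldehyde
Product: 13 2-(4-bromo-2,6-dimethoxyphenoxy)-4,6-dimethoxybenzaldehyde (D–E aldehyde)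
Conditions: K2CO3 (2 equiv), DMSO, 120 °C, Ar
Reagents that add atoms: none
Why: Nucleophilic aromatic substitution ortho to the formyl group of 12, whose two methoxy groups are meta to the fluorine; the unactivated C–Br bond of 11 should not react.

Step 6
Reactants: 13 D–E aldehyde
Product: 15 2-(4-bromo-2,6-dimethoxyphenoxy)-4,6-dimethoxyphenol (D–E phenol), via aryl formate 14 (not isolated)
Conditions: mCPBA (1.3 equiv), NaHCO3, CH2Cl2, 0 °C to rt; then K2CO3 (0.2 equiv), MeOH, rt
Reagents that add atoms: 3-chloroperbenzoic acid, OOC(=O)c1cccc(Cl)c1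
Why: Dakin-type Baeyer–Villiger oxidation as in step 2; it places the hydroxyl of ring E between the ring D ether and a methoxy group.

Step 7
Reactants: 15 D–E phenol; 2 4-fluoro-2,6-dimethoxybenzaldehyde
Product: 16 4-[2-(4-bromo-2,6-dimethoxyphenoxy)-4,6-dimethoxyphenoxy]-2,6-dimethoxybenzaldehyde (D–E–F aldehyde)
Conditions: K2CO3 (2 equiv), DMSO, 110 °C, Ar
Reagents that add atoms: none
Why: Nucleophilic aromatic substitution as in step 1; the hindered phenoxide of 15 meets an unhindered carbon para to the formyl group.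

Step 8
Reactants: 16 D–E–F aldehyde
Product: 18 4-[2-(4-bromo-2,6-dimethoxyphenoxy)-4,6-dimethoxyphenoxy]-2,6-dimethoxyphenol (D–E–F phenol), via aryl formate 17 (not isolated)
Conditions: mCPBA (1.3 equiv), NaHCO3, CH2Cl2, 0 °C to rt; then K2CO3 (0.2 equiv), MeOH, rt
Reagents that add atoms: 3-chloroperbenzoic acid, OOC(=O)c1cccc(Cl)c1
Why: Dakin-type Baeyer–Villiger oxidation as in step 2.

Step 9
Reactants: 18 D–E–F phenol; 19 (3,4,5-trimethoxyphenyl)boronic acid (2.5 equiv)
Product: 20 5-bromo-2-{2-[3,5-dimethoxy-4-(3,4,5-trimethoxyphenoxy)phenoxy]-3,5-dimethoxyphenoxy}-1,3-dimethoxybenzene (D–E–F–G bromide)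
Conditions: Cu(OAc)2 (1.5 equiv), pyridine (5 equiv), 4 Å molecular sieves, CH2Cl2, rt, dry air
Reagents that add atoms: none
Why: Chan–Lam oxidative coupling: the aryl group passes from boron to divalent copper and C–O reductive elimination from a trivalent copper aryl phenoxide forms the ether at room temperature; the method accepts di-ortho-substituted phenols and leaves the C–Br bond untouched.

Step 10
Reactants: 20 D–E–F–G bromide
Product: 21 4-{2-[3,5-dimethoxy-4-(3,4,5-trimethoxyphenoxy)phenoxy]-3,5-dimethoxyphenoxy}-3,5-dimethoxyphenol (D–E–F–G phenol)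
Conditions: Pd2(dba)3 (2 mol %), tBuXPhos (8 mol %), KOH (3 equiv), 1,4-dioxane/H2O, 100 °C; then aq. HCl
Reagents that add atoms: potassium hydroxide, [K+].[OH-]
Why: Palladium-catalysed hydroxylation of an aryl bromide (oxidative addition to zerovalent palladium, bromide–hydroxide exchange, C–O reductive elimination from the bulky biarylphosphine complex); the bromide has two free ortho positions and the ethers are inert to KOH.

Step 11
Reactants: 21 D–E–F–G phenol; 22 squaric acid dichloride (3,4-dichlorocyclobut-3-ene-1,2-dione, 1.5 equiv)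
Product: 24 3-methoxy-4-(ArE-oxy)cyclobut-3-ene-1,2-dione (mixed squarate; ArE–O is the aryloxy group of 21), via chloro aryloxy squarate 23 (not isolated)
Conditions: Et3N (1.1 equiv), CH2Cl2, −78 °C; then MeOH (3 equiv), Et3N (1.5 equiv), −78 to −20 °C
Reagents that add atoms: methanol, CO
Why: Two addition–eliminations at the vinylogous acid chloride carbons of 22, first by the phenoxide of 21 and then by methanol; the later C6–O–ring D bond of ring C is thus made like an ester bond and not by arylation.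

Step 12
Reactants: 24 mixed squarate
Product: 25 4-hydroxy-3-methoxy-2-(ArE-oxy)cyclobut-2-en-1-one (racemic)
Conditions: LiAlH(OtBu)3 (1.1 equiv), THF, −78 to −40 °C; pH 7 phosphate buffer
Reagents that add atoms: none
Why: 1,2-Reduction of one ketone by a mild bulky hydride: the carbonyl next to C–OMe should be attacked, because the other carbonyl is the vinylogous ester carbonyl of the stronger donor methoxy (the regiochemistry known for additions to unsymmetrical cyclobutenediones); the new stereocentre forms as a racemate and is lost in step 14.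

Step 13
Reactants: 25 hydroxycyclobutenone
Product: 26 4-(tert-butyldimethylsilyloxy)-3-methoxy-2-(ArE-oxy)cyclobut-2-en-1-one (racemic)
Conditions: TBSCl (1.3 equiv), imidazole (2.5 equiv), DMF, 0 °C to rt
Reagents that add atoms: tert-butyldimethylsilyl chloride, CC(C)(C)[Si](C)(C)Cl
Why: Silylation of the secondary alcohol under non-acidic conditions, so that the acid-labile hydroxycyclobutenone does not lose methanol and the ketene of step 14 cannot be trapped by a free hydroxyl.

Step 14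
Reactants: 26 silyloxycyclobutenone; 10 A–B ethynyl ether (1.5 equiv)
Product: 31 2-(tert-butyldimethylsilyloxy)-3-methoxy-4-(ArE-oxy)-5-(ArW-oxy)phenol (protected heptamer; ArW–O is the aryloxy group of 5), via vinylketene 27 (not isolated), via cyclobutenone adduct 28 (not isolated), via dienylketene 29 (not isolated), via cyclohexadienone 30 (not isolated)
Conditions: toluene (0.05 M), 80 °C then 110 °C, Ar, sealed tube
Reagents that add atoms: none
Why: Proposed new method: on heating, 26 should open by 4π electrocyclic ring opening (silyloxy group rotating outward) to vinylketene 27, whose ketene C=C should add to the electron-rich triple bond of 10 in a regioselective [2+2] cycloaddition (ketene carbonyl carbon to the unsubstituted alkyne carbon) to give 28, and a second 4π opening (aryloxy outward, alkenyl inward) to dienylketene 29, 6π electrocyclization to dienone 30 and enolization should give phenol 31. The closest known reaction type is the Danheiser benzannulation of cyclobutenones with alkoxy- and siloxyalkynes, and the last three events are those of the Moore ring expansion of 4-alkenyl-4-oxycyclobutenones; new are the fully oxygenated, squaric-acid-derived cyclobutenone and the aryl ethynyl ether as partner. Ring C is closed by the 6π electrocyclization (bond from the ketene carbon, later C3, to the silyloxy-bearing alkene terminus, later C4), after the [2+2] step has joined the two fragments through the C1–C6 bond. No stereocentre remains, since the racemic centres of 26, 28 and 30 all become sp2 carbons of ring C. The one selectivity needed, C2–H next to C1–O–ring B next to C6–O–ring D, should follow from the polarity of the partners (nucleophilic terminal carbon of the ynol ether, electrophilic ketene carbon) and from the fixed order of the substituents in 26. The hydroxyl formed from the ketene carbon is the free C3–OH of the target, so nothing has to be adjusted afterwards.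

Step 15
Reactants: 31 protected heptamer
Product: 32 CNP0351377.0 (heptamer with 17 free OH, achiral)
Conditions: BBr3 (35 equiv), CH2Cl2, −78 °C to rt, Ar; then H2O, 0 °C; Sephadex LH-20 under Ar
Reagents that add atoms: none
Why: Lewis-acid dealkylation: BBr3 should cleave the 15 aryl methyl ethers by bromide attack at methyl and the aryl silyl ether at silicon, while the diaryl ether bonds offer no carbon for substitution; no stereocentre is present.

**Compound list** (ArW–O = aryloxy group of phenol 5; ArE–O = aryloxy group of phenol 21)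

1 | 2,4,6-trimethoxyphenol | COc1cc(OC)c(O)c(OC)c1 | starting material
2 | 4-fluoro-2,6-dimethoxybenzaldehyde | COc1cc(F)cc(OC)c1C=O | starting material
3 | 2,6-dimethoxy-4-(2,4,6-trimethoxyphenoxy)benzaldehyde | COc1cc(OC)c(Oc2cc(OC)c(C=O)c(OC)c2)c(OC)c1 | intermediate
4 | 2,6-dimethoxy-4-(2,4,6-trimethoxyphenoxy)phenyl formate | COc1cc(OC)c(Oc2cc(OC)c(OC=O)c(OC)c2)c(OC)c1 | intermediate (not isolated)
5 | 2,6-dimethoxy-4-(2,4,6-trimethoxyphenoxy)phenol | COc1cc(OC)c(Oc2cc(OC)c(O)c(OC)c2)c(OC)c1 | intermediate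
6 | trichloroethylene | ClC=C(Cl)Cl | starting material
7 | 2-[(E)-1,2-dichloroethenyloxy]-1,3-dimethoxy-5-(2,4,6-trimethoxyphenoxy)benzene | COc1cc(OC)c(Oc2cc(OC)c(O/C(Cl)=C\Cl)c(OC)c2)c(OC)c1 | intermediate
8 | 2-(chloroethynyloxy)-1,3-dimethoxy-5-(2,4,6-trimethoxyphenoxy)benzene | COc1cc(OC)c(Oc2cc(OC)c(OC#CCl)c(OC)c2)c(OC)c1 | intermediate (not isolated)
9 | lithium [2,6-dimethoxy-4-(2,4,6-trimethoxyphenoxy)phenoxy]ethynide | COc1cc(OC)c(Oc2cc(OC)c(OC#C[Li])c(OC)c2)c(OC)c1 | intermediate (not isolated)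
10 | 2-(ethynyloxy)-1,3-dimethoxy-5-(2,4,6-trimethoxyphenoxy)benzene | COc1cc(OC)c(Oc2cc(OC)c(OC#C)c(OC)c2)c(OC)c1 | intermediate
11 | 4-bromo-2,6-dimethoxyphenol | COc1cc(Br)cc(OC)c1O | starting material
12 | 2-fluoro-4,6-dimethoxybenzaldehyde | COc1cc(F)c(C=O)c(OC)c1 | starting material
13 | 2-(4-bromo-2,6-dimethoxyphenoxy)-4,6-dimethoxybenzaldehyde | COc1cc(Oc2c(OC)cc(Br)cc2OC)c(C=O)c(OC)c1 | intermediate
14 | 2-(4-bromo-2,6-dimethoxyphenoxy)-4,6-dimethoxyphenyl formate | COc1cc(Oc2c(OC)cc(Br)cc2OC)c(OC=O)c(OC)c1 | intermediate (not isolated)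
15 | 2-(4-bromo-2,6-dimethoxyphenoxy)-4,6-dimethoxyphenol | COc1cc(Oc2c(OC)cc(Br)cc2OC)c(O)c(OC)c1 | intermediate
16 | 4-[2-(4-bromo-2,6-dimethoxyphenoxy)-4,6-dimethoxyphenoxy]-2,6-dimethoxybenzaldehyde | COc1cc(Oc2c(OC)cc(Br)cc2OC)c(Oc2cc(OC)c(C=O)c(OC)c2)c(OC)c1 | intermediate
17 | 4-[2-(4-bromo-2,6-dimethoxyphenoxy)-4,6-dimethoxyphenoxy]-2,6-dimethoxyphenyl formate | COc1cc(Oc2c(OC)cc(Br)cc2OC)c(Oc2cc(OC)c(OC=O)c(OC)c2)c(OC)c1 | intermediate (not isolated)
18 | 4-[2-(4-bromo-2,6-dimethoxyphenoxy)-4,6-dimethoxyphenoxy]-2,6-dimethoxyphenol | COc1cc(Oc2c(OC)cc(Br)cc2OC)c(Oc2cc(OC)c(O)c(OC)c2)c(OC)c1 | intermediate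
19 | (3,4,5-trimethoxyphenyl)boronic acid | COc1cc(B(O)O)cc(OC)c1OC | starting material
20 | 5-bromo-2-{2-[3,5-dimethoxy-4-(3,4,5-trimethoxyphenoxy)phenoxy]-3,5-dimethoxyphenoxy}-1,3-dimethoxybenzene | COc1cc(Oc2c(OC)cc(Br)cc2OC)c(Oc2cc(OC)c(Oc3cc(OC)c(OC)c(OC)c3)c(OC)c2)c(OC)c1 | intermediate
21 | 4-{2-[3,5-dimethoxy-4-(3,4,5-trimethoxyphenoxy)phenoxy]-3,5-dimethoxyphenoxy}-3,5-dimethoxyphenol | Oc1cc(OC)c(Oc2cc(OC)cc(OC)c2Oc2cc(OC)c(Oc3cc(OC)c(OC)c(OC)c3)c(OC)c2)c(OC)c1 | intermediate
22 | squaric acid dichloride (3,4-dichlorocyclobut-3-ene-1,2-dione) | O=C1C(Cl)=C(Cl)C1=O | starting material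
23 | 3-chloro-4-(ArE-oxy)cyclobut-3-ene-1,2-dione | O=C1C(=O)C(Oc2cc(OC)c(Oc3cc(OC)cc(OC)c3Oc3cc(OC)c(Oc4cc(OC)c(OC)c(OC)c4)c(OC)c3)c(OC)c2)=C1Cl | intermediate (not isolated)
24 | 3-methoxy-4-(ArE-oxy)cyclobut-3-ene-1,2-dione | COC1=C(Oc2cc(OC)c(Oc3cc(OC)cc(OC)c3Oc3cc(OC)c(Oc4cc(OC)c(OC)c(OC)c4)c(OC)c3)c(OC)c2)C(=O)C1=O | intermediate
25 | 4-hydroxy-3-methoxy-2-(ArE-oxy)cyclobut-2-en-1-one (racemic) | COC1=C(Oc2cc(OC)c(Oc3cc(OC)cc(OC)c3Oc3cc(OC)c(Oc4cc(OC)c(OC)c(OC)c4)c(OC)c3)c(OC)c2)C(=O)C1O | intermediate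
26 | 4-(tert-butyldimethylsilyloxy)-3-methoxy-2-(ArE-oxy)cyclobut-2-en-1-one (racemic) | COC1=C(Oc2cc(OC)c(Oc3cc(OC)cc(OC)c3Oc3cc(OC)c(Oc4cc(OC)c(OC)c(OC)c4)c(OC)c3)c(OC)c2)C(=O)C1O[Si](C)(C)C(C)(C)C | intermediate
27 | (3Z)-4-(tert-butyldimethylsilyloxy)-3-methoxy-2-(ArE-oxy)buta-1,3-dien-1-one (vinylketene) | O=C=C(Oc1cc(OC)c(Oc2cc(OC)cc(OC)c2Oc2cc(OC)c(Oc3cc(OC)c(OC)c(OC)c3)c(OC)c2)c(OC)c1)/C(OC)=C/O[Si](C)(C)C(C)(C)C | intermediate (not isolated)
28 | 4-[(Z)-2-(tert-butyldimethylsilyloxy)-1-methoxyethenyl]-4-(ArE-oxy)-3-(ArW-oxy)cyclobut-2-en-1-one (racemic) | O=C1C=C(Oc2c(OC)cc(Oc3c(OC)cc(OC)cc3OC)cc2OC)C1(Oc1cc(OC)c(Oc2cc(OC)cc(OC)c2Oc2cc(OC)c(Oc3cc(OC)c(OC)c(OC)c3)c(OC)c2)c(OC)c1)/C(OC)=C/O[Si](C)(C)C(C)(C)C | intermediate (not isolated)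
29 | (3Z,5Z)-6-(tert-butyldimethylsilyloxy)-5-methoxy-4-(ArE-oxy)-3-(ArW-oxy)hexa-1,3,5-trien-1-one (dienylketene) | O=C=C\C(Oc1c(OC)cc(Oc2c(OC)cc(OC)cc2OC)cc1OC)=C(Oc1cc(OC)c(Oc2cc(OC)cc(OC)c2Oc2cc(OC)c(Oc3cc(OC)c(OC)c(OC)c3)c(OC)c2)c(OC)c1)/C(OC)=C/O[Si](C)(C)C(C)(C)C | intermediate (not isolated)
30 | 6-(tert-butyldimethylsilyloxy)-5-methoxy-4-(ArE-oxy)-3-(ArW-oxy)cyclohexa-2,4-dien-1-one (racemic) | O=C1C=C(Oc2c(OC)cc(Oc3c(OC)cc(OC)cc3OC)cc2OC)C(Oc2cc(OC)c(Oc3cc(OC)cc(OC)c3Oc3cc(OC)c(Oc4cc(OC)c(OC)c(OC)c4)c(OC)c3)c(OC)c2)=C(OC)C1O[Si](C)(C)C(C)(C)C | intermediate (not isolated)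
31 | 2-(tert-butyldimethylsilyloxy)-3-methoxy-4-(ArE-oxy)-5-(ArW-oxy)phenol (heptamer with 15 OMe, one OTBS, one free OH on ring C) | Oc1cc(Oc2c(OC)cc(Oc3c(OC)cc(OC)cc3OC)cc2OC)c(Oc2cc(OC)c(Oc3cc(OC)cc(OC)c3Oc3cc(OC)c(Oc4cc(OC)c(OC)c(OC)c4)c(OC)c3)c(OC)c2)c(OC)c1O[Si](C)(C)C(C)(C)C | intermediate
32 | CNP0351377.0, heptamer with 17 free OH (achiral) | Oc1cc(O)c(Oc2cc(O)c(Oc3cc(O)c(O)c(O)c3Oc3cc(O)c(Oc4cc(O)cc(O)c4Oc4cc(O)c(Oc5cc(O)c(O)c(O)c5)c(O)c4)c(O)c3)c(O)c2)c(O)c1 | target

**Count and risk**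

Total step count: 15. Longest linear sequence: 11 steps (steps 5 to 15).

Steps most likely to fail:

Step 14 (Proposed new method). The vinylketene from 26 may re-close or dimerize faster than it is intercepted by the hindered ynol ether, and 10 may polymerize at the temperature the ring opening needs. The fallback uses known reactions, sets out from 7 and 20 and comes back to the route at 32. Acetylide 9, made from 7 as in step 4 but not quenched, would be added to dimethyl squarate at −78 °C to give 4-hydroxy-2,3-dimethoxy-4-[(ArW-oxy)ethynyl]cyclobut-2-en-1-one F1. Moore rearrangement of this alkynyl hydroxycyclobutenone in refluxing p-xylene would give 2,3-dimethoxy-5-(ArW-oxy)-1,4-benzoquinone F2, which already holds ring C with its five oxygens and the ring B ether. Reduction with Na2S2O4 would give 2,3-dimethoxy-5-(ArW-oxy)benzene-1,4-diol F3. Benzylation of the less hindered hydroxyl, the one next to the ring C–H (BnBr 1 equiv, K2CO3, acetone), would give 4-(benzyloxy)-2,3-dimethoxy-6-(ArW-oxy)phenol F4. Copper-catalysed Ullmann coupling of the remaining hydroxyl with bromide 20 (CuI, picolinic acid, K3PO4, DMSO, 90 °C) would give the heptamer with 16 methyl ethers and one benzyl ether F5, and BBr3 as in step 15 would give 32.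

Step 12. Hydride may be delivered to the wrong carbonyl (poor discrimination between the two vinylogous ester carbonyls), or the hydroxycyclobutenone may lose methanol on work-up. The fallback sets out from 21 and 22 and comes back at 26; it removes the regiochemical question by symmetry. Two equivalents of 21 with 22 and Et3N would give 3,4-bis(ArE-oxy)cyclobut-3-ene-1,2-dione F6. Reduction with LiAlH(OtBu)3 would give 4-hydroxy-2,3-bis(ArE-oxy)cyclobut-2-en-1-one F7, and TBSCl with imidazole would give 4-(tert-butyldimethylsilyloxy)-2,3-bis(ArE-oxy)cyclobut-2-en-1-one F8. NaOMe (1 equiv) in THF/MeOH at −40 °C would then exchange only the aryloxy group on the β-carbon of the enone (conjugate addition–elimination), giving 26 and returning one equivalent of 21.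

Step 9. The electron-rich, di-ortho-substituted phenol may be oxidized by divalent copper and air faster than the C–O bond forms, and the boronic acid may be lost by protodeboronation. The fallback sets out from 18 and comes back at 20; it builds ring G by the chemistry of steps 1 and 2. SNAr of 18 with 2 (K2CO3, DMSO, 110 °C) would give 4-{4-[2-(4-bromo-2,6-dimethoxyphenoxy)-4,6-dimethoxyphenoxy]-2,6-dimethoxyphenoxy}-2,6-dimethoxybenzaldehyde F9. Dakin oxidation (mCPBA; then K2CO3, MeOH) would give 4-{4-[2-(4-bromo-2,6-dimethoxyphenoxy)-4,6-dimethoxyphenoxy]-2,6-dimethoxyphenoxy}-2,6-dimethoxyphenol F10, and methylation (MeI, K2CO3, acetone) would give 20.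

**Further compounds**

F1 | step 14 | 4-hydroxy-2,3-dimethoxy-4-{[2,6-dimethoxy-4-(2,4,6-trimethoxyphenoxy)phenoxy]ethynyl}cyclobut-2-en-1-one (racemic) | COC1=C(OC)C(O)(C#COc2c(OC)cc(Oc3c(OC)cc(OC)cc3OC)cc2OC)C1=O
F2 | step 14 | 2,3-dimethoxy-5-[2,6-dimethoxy-4-(2,4,6-trimethoxyphenoxy)phenoxy]-1,4-benzoquinone | COC1=C(OC)C(=O)C(Oc2c(OC)cc(Oc3c(OC)cc(OC)cc3OC)cc2OC)=CC1=O
F3 | step 14 | 2,3-dimethoxy-5-[2,6-dimethoxy-4-(2,4,6-trimethoxyphenoxy)phenoxy]benzene-1,4-diol | COc1c(OC)c(O)c(Oc2c(OC)cc(Oc3c(OC)cc(OC)cc3OC)cc2OC)cc1O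
F4 | step 14 | 4-(benzyloxy)-2,3-dimethoxy-6-[2,6-dimethoxy-4-(2,4,6-trimethoxyphenoxy)phenoxy]phenol | COc1c(OC)c(O)c(Oc2c(OC)cc(Oc3c(OC)cc(OC)cc3OC)cc2OC)cc1OCc1ccccc1
F5 | step 14 | heptamer with 16 methyl ethers and one benzyl ether (benzyl on the ring C oxygen next to the ring C–H) | COc1c(OC)c(Oc2cc(OC)c(Oc3cc(OC)cc(OC)c3Oc3cc(OC)c(Oc4cc(OC)c(OC)c(OC)c4)c(OC)c3)c(OC)c2)c(Oc2c(OC)cc(Oc3c(OC)cc(OC)cc3OC)cc2OC)cc1OCc1ccccc1
F6 | step 12 | 3,4-bis(ArE-oxy)cyclobut-3-ene-1,2-dione | O=C1C(=O)C(Oc2cc(OC)c(Oc3cc(OC)cc(OC)c3Oc3cc(OC)c(Oc4cc(OC)c(OC)c(OC)c4)c(OC)c3)c(OC)c2)=C1Oc1cc(OC)c(Oc2cc(OC)cc(OC)c2Oc2cc(OC)c(Oc3cc(OC)c(OC)c(OC)c3)c(OC)c2)c(OC)c1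
F7 | step 12 | 4-hydroxy-2,3-bis(ArE-oxy)cyclobut-2-en-1-one (racemic) | O=C1C(Oc2cc(OC)c(Oc3cc(OC)cc(OC)c3Oc3cc(OC)c(Oc4cc(OC)c(OC)c(OC)c4)c(OC)c3)c(OC)c2)=C(Oc2cc(OC)c(Oc3cc(OC)cc(OC)c3Oc3cc(OC)c(Oc4cc(OC)c(OC)c(OC)c4)c(OC)c3)c(OC)c2)C1O
F8 | step 12 | 4-(tert-butyldimethylsilyloxy)-2,3-bis(ArE-oxy)cyclobut-2-en-1-one (racemic) | O=C1C(Oc2cc(OC)c(Oc3cc(OC)cc(OC)c3Oc3cc(OC)c(Oc4cc(OC)c(OC)c(OC)c4)c(OC)c3)c(OC)c2)=C(Oc2cc(OC)c(Oc3cc(OC)cc(OC)c3Oc3cc(OC)c(Oc4cc(OC)c(OC)c(OC)c4)c(OC)c3)c(OC)c2)C1O[Si](C)(C)C(C)(C)C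
F9 | step 9 | 4-{4-[2-(4-bromo-2,6-dimethoxyphenoxy)-4,6-dimethoxyphenoxy]-2,6-dimethoxyphenoxy}-2,6-dimethoxybenzaldehyde | COc1cc(Oc2c(OC)cc(Br)cc2OC)c(Oc2cc(OC)c(Oc3cc(OC)c(C=O)c(OC)c3)c(OC)c2)c(OC)c1
F10 | step 9 | 4-{4-[2-(4-bromo-2,6-dimethoxyphenoxy)-4,6-dimethoxyphenoxy]-2,6-dimethoxyphenoxy}-2,6-dimethoxyphenol | COc1cc(Oc2c(OC)cc(Br)cc2OC)c(Oc2cc(OC)c(Oc3cc(OC)c(O)c(OC)c3)c(OC)c2)c(OC)c1
A1 | direct plan | 6-iodo-2,3,4-trimethoxyphenyl methanesulfonate | COc1cc(I)c(OS(C)(=O)=O)c(OC)c1OC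
A2 | direct plan | 2-iodo-4,6-dimethoxyphenyl methanesulfonate | COc1cc(I)c(OS(C)(=O)=O)c(OC)c1
A3 | direct plan | 5-{4-[2-(4-iodo-2,6-dimethoxyphenoxy)-4,6-dimethoxyphenoxy]-2,6-dimethoxyphenoxy}-1,2,3-trimethoxybenzene (D–E–F–G tetramer iodide) | COc1cc(Oc2c(OC)cc(Oc3c(Oc4c(OC)cc(I)cc4OC)cc(OC)cc3OC)cc2OC)cc(OC)c1OC
A4 | direct plan | 6-[2,6-dimethoxy-4-(2,4,6-trimethoxyphenoxy)phenoxy]-2,3,4-trimethoxyphenol (A–B–C trimer phenol) | COc1cc(Oc2c(OC)cc(Oc3c(OC)cc(OC)cc3OC)cc2OC)c(O)c(OC)c1OC
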